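The numbers in the tables were computed with constants of no real substance; the scatter is artificial.

How much target stands in the flask at 8.0 min, and which option raises it most?

all flasks: gas phase 1.1 mM (held); impurity 8.7 µM
- delta: solid substrate 22 mM; free catalyst 29 µM; run made earlier
- eta: solid substrate 22 mM; free catalyst 66 µM; run made earlier
- gamma: solid substrate 44 mM; free catalyst 44 µM; run made earlier
- flask: solid substrate 22 mM; free catalyst 44 µM; time 8.0 min

| run | time / min | target / % |
|---|---|---|
| delta | 0.833 | 0.7 |
| delta | 2.50 | 4.5 |
| delta | 4.00 | 7.5 |
| delta | 6.00 | 11.1 |
| delta | 10.0 | 17.8 |
| eta | 0.833 | 2.7 |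
| eta | 2.50 | 10.7 |
| eta | 4.00 | 18.3 |
| eta | 6.00 | 27.9 |
| eta | 10.0 | 42.0 |
| gamma | 2.00 | 2.8 |
| gamma | 4.00 | 6.8 |
| gamma | 6.00 | 9.4 |
| gamma | 8.00 | 11.8 |
| gamma | 10.0 | 14.1 |

(readings scatter by 0.3 percentage points)

- solid substrate is a solid; its amount is given per volume of the solution
- the earlier runs were read with a standard deviation of 0.3 percentage points
- at the start none of the gas phase is in solution
- at the start none of the solid substrate is in solution

- grey: doubling the dissolution coefficient of the solid substrate, all else as stated
- teal: doubling the amount of free catalyst, all else as stated
- amber: doubling the saturation concentration of gas phase, all else as stated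
- ochre: doubling the solubility of the solid substrate, all else as stated

1. target at 8.0 min, in percent of the solid substrate charged
2. the change that raises the amount of target at 8.0 min, in percent of the solid substrate charged most ("none" if none brings more than 2 percentage points) (grey / teal / amber / ochre / none)
3. amount of target at 8.0 min, in percent of the solid substrate charged, after ochre

Take the main step first, with target proportional to charged catalyst times time. Scaled to the flask, delta's reading at 10.0 min gives 21.6% and eta's at 6.00 min gives 24.8%, a gap of 3.2 percentage points against a scatter of 0.3 points.

Now add the impurity as a catalyst poison, each impurity taking one free catalyst. The quantity to carry is the working catalyst, the charge less the impurity: 35.3 µM in the flask, or 80.2% of its charge. A run's time, multiplied by its working catalyst over the flask's, becomes flask-time. Delta's reading then stands at 5.75 min and eta's at 9.74 min. Scaling now gives 24.8% and 22.9%, so the gap narrows and changes sign: on these two readings, target per flask-minute is lower at the later flask-time.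

Adding that curvature means reading between the two points instead of through zero, which gives 23.5% at 8.0 min. That is the reckoning committed to here. Gamma, with the flask's catalyst and doubled solid, holds 11.8% of its own charge at that time, or 23.6% of the flask's charge. The three runs differ in catalyst and solid charge, so the clock speaks to teal and not to the other options.

The forecast gives 23.3%, chooses teal and puts ochre at 37%, adding: “The orders in gas and in dissolved substrate are untested.”

The flask gives 24.1%, which is 0.60 points above the reckoning here. Ochre adds 23 points and teal 21 points, so ochre leads and reaches 46.8%.

    target ⇌ isomer of the product (K = 13.5, k = 0.00135 s⁻¹)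
    gas phase ⇌ dissolved gas, rate k2*(csat - [dissolved gas]) (kL = 0.645 s⁻¹)
    solid substrate ⇌ starting material, rate k3*(cs3 - [starting material]) while solid is left; crystals form when [starting material] > cs3 (solubility = 5.90 mM, k = 0.0172 s⁻¹)
    free catalyst + impurity → spent catalyst (k = 1.45 × 10⁵ M⁻¹ s⁻¹)
    starting material + dissolved gas + free catalyst → free catalyst + target (k = 86100 M⁻² s⁻¹)

The neighbouring flask has the same recipe with 0.075 mM of free catalyst. Its working catalyst is 88.4% of its charge, and its state at 8.00 min shows free catalyst at 88.4%. Its 8.0 min stands at 15.0 min on the clock, between eta's 9.74 min and 16.2 min. Reading between eta's 27.9% and 42.0% puts target at 39.4%. The neighbouring flask gives 39.7% of target, with 12.8% as isomer of the product.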